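## Analysis of the target

Target 17 is a diaryl ether of two benzene rings and has no stereocentre; its only non-aromatic double bond is the trisubstituted prenyl alkene, which has no E/Z isomers. Ring A carries CO2Me on C1, the ether oxygen on C2, H on C3, CH3 on C4, the prenyl group on C5 and a free OH on C6 that is hydrogen-bonded to the ester (the systematic names in the compound list number this benzoate the other way round, so C6 becomes 2, C5 becomes 3 and C2 becomes 6). Ring B carries the ether oxygen on C1', CH2OH on C2' and methoxy groups on C4' and C6'. The sensitive groups are the prenyl alkene (acid closes it onto the C6 phenol to a chroman, and boranes add to it), the benzylic alcohol, the free phenol and the ester. The difficulty is the ether oxygen, which has the ester ortho to it on ring A and two ortho substituents on ring B, so a direct aryl–oxygen coupling is badly hindered. In addition, two carboxyl-level carbons (C1 ester kept, C2' branch reduced) and three phenolic oxygens (two methylated, one free) must be told apart. The strategy rests on ring B: oxygens on C4' and C6' meta to each other, a one-carbon branch on C2' and the ether oxygen on C1' form the pattern of a seven-carbon 2,4,6-tricarbonyl ester chain folded by an aldol between its two ends. If the terminal CH2 of that chain already carries the ring A oxygen, the crowded ether bond only has to be made at an sp3 carbon.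

## Retrosynthetic reasoning

Chain and ring B numbering correspond as follows: chain C7 = C1', C2 = C2', C3 = C3', C4 = C4', C5 = C5', C6 = C6'; the ester carbon C1 becomes the branch carbon on C2'.

**17 to 15.** The CH2OH group on C2' is taken back to a methyl ester, giving diester 15. The branch carbon must arrive at the acid oxidation level because the ring-forming aldol needs an acceptor ketone activated by an ester. The forward step has to reduce the ring B ester and spare the ring A ester. The ring B ester has one ortho substituent. The ring A ester has two, one of them the C6 oxygen, which as phenoxide 16 turns the ester into a vinylogous carboxylate. Making 16 before the hydride is added also keeps the acidic proton from generating borane next to the prenyl alkene.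

**15 to 13 and 14.** The two O–CH3 bonds on ring B are cut, because the aromatisation delivers the C4' and C6' oxygens as free phenols. The forward step must methylate these two phenols, neither of which is ortho to a carbonyl, and leave the C6 hydroxyl of ring A, which is chelated to its ester and flanked by the prenyl group.

**13 to 11.** The C1'–C2' bond of ring B is cut. This is the bond between the carbon bearing the ether oxygen and the carbon bearing the branch. Cutting it unfolds ring B into the linear trioxo ester 11, in which every ring B oxygen is a ketone and the ether oxygen sits on a CH2 group. Cutting the aryl–oxygen bond instead would require a coupling at the crowded centre. The chain has a CH2 terminus at one end only, so only one six-membered aldol is possible, and the regiochemistry of ring B is fixed by the chain. The forward step is an intramolecular aldol through 12, followed by dehydration and enolisation.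

**11 to 6 and 7.** The chain bond C5–C6 is cut, giving Weinreb amide 6 as acyl donor and dioxo ester 7 as nucleophile. The dianion 9 of 7 has a single terminal carbanion, so there is no question of site. Cutting C2–C3 instead would need an oxalate acylation of a diketone with two different termini, one of them the aryloxymethylene group. The forward step is a γ-acylation that stops at the ketone stage through the chelated adduct 10, with the phenol masked as lithium salt 8.

**6 to 4 and 5.** The O–CH2 bond is cut. This is where the hindered ether oxygen is attached, by SN2 at a primary carbon next to a carbonyl. The forward step must alkylate the C2 hydroxyl, which lies next to a ring hydrogen, in preference to the C6 hydroxyl next to the prenyl group.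

**4 to 1 and 2.** The bond from C5 to the prenyl CH2 is cut. Benzoate 1 is symmetric, so its two open ring positions are identical and mono-prenylation can give only one product. The forward step, through phenoxide 3, must favour C- over O-alkylation and one alkylation over two.

## Alternatives that were turned down

**Alternative 1:** Ring A is cut at C1–C2 and C3–C4. The four carbons C4, C5, C6 and C1 come from the fully substituted 2-pyranone A1, and C2–C3 from the ring B aryl ethynyl ether A2. The forward key step is a thermal [4+2] cycloaddition followed by decarboxylative cycloreversion of the bridged lactone, giving the doubly protected target A3.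
- For: the polarity is matched, since the nucleophilic CH terminus of A2 meets the pyranone carbon bearing the methyl group and the oxygen-bearing alkyne carbon meets the ester-bearing carbon. Every ring A substituent is placed by construction. The route never has to distinguish two esters or three phenols, and on that point it is stronger than the chosen plan.
- Against: A1 is a tetrasubstituted pyranone whose 4-alkoxy group lowers its electrophilicity and whose reacting terminus is hindered, so high temperatures are needed, and A2 is prone to polymerise under them. Both partners need several steps each. A3 still needs removal of a MOM and a silyl group, the former with acid next to the prenyl-flanked phenol.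
- Comparison: the chosen route reaches 17 in six steps without protecting groups, and its ring closure is intramolecular.

**Alternative 2:** The C2–O and C1–C(=O) bonds of ring A are cut together. Ring A comes from the silyl aryl triflate A4 as its C1–C2 aryne, and ring B from the aryl methyl carbonate A5. In the forward key step, fluoride-triggered elimination of A4 gives the aryne, the phenoxide derived from A5 adds at C2, and the C1 aryl anion takes the methoxycarbonyl group from a further molecule of A5, giving A6 and releasing the next phenoxide.
- For: the crowded ether and the ester are made in one operation. Ring B arrives with its branch carbon as an acetal, so the two carboxyl-level carbons never have to be differentiated; this is a real advantage over the chosen route.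
- Against: A4 is a pentasubstituted arene carrying silyl, triflate, MOM, methyl and prenyl groups and would take many steps. The phenoxide from A5 has two ortho substituents and adds slowly to an aryne. The aryl anion may be protonated instead of acylated. The end-game still needs acetal hydrolysis, reduction and MOM removal.
- Comparison: the chosen strategy makes the same ether by alkylation at an sp3 carbon and has no protecting groups; what it offers in place of a pre-differentiated branch is the large steric and electronic difference between the two esters of 15.

**Alternative 3:** Ring A is cut at C2–C3 and C1–C6. The diene is the bis(trimethylsilyl) ketene acetal A8 of racemic lavandulic acid A7, and the dienophile is the aryloxypropiolate A9. The forward key step is a [4+2] cycloaddition; the adduct aromatises by loss of a silanol and gives the O-silyl target A10 with its C6 phenol free after work-up.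
- For: the C4 methyl and C5 prenyl groups come from an acyclic acid, so no aromatic prenylation is needed. The chelated phenol is formed directly, only one silyl group remains to be removed, and the sequence is short. On aromatic regiochemistry it is at least as good as the chosen route.
- Against: A8 is a tetrasubstituted ketene acetal on a 2,3-disubstituted diene. A9 is a push–pull alkyne whose acceptor carbon carries the aryloxy donor, so it is a weak dienophile, and open-chain Michael addition or [2+2] addition can compete with this intermolecular step. Making A9 requires an oxygen–alkyne bond on a ring B phenol with two ortho substituents, which is the same steric problem the target poses.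
- Comparison: the chosen strategy attaches the ether oxygen with the unhindered bromide 5 and closes its ring intramolecularly.

Key step: step 4

Assumption: compounds 9 to 12 are drawn as single tautomers or ion pairs although they exist as enol mixtures and aggregates, and 12 is a racemic mixture of diastereomers whose stereocentres disappear on aromatisation.

## Route

Step 1
Reactants: 1 methyl 2,6-dihydroxy-4-methylbenzoate; 2 prenyl bromide (1-bromo-3-methylbut-2-ene)
Product: 4 methyl 2,6-dihydroxy-4-methyl-3-(3-methylbut-2-en-1-yl)benzoate, via monosodium phenoxide 3 (not isolated)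
Conditions: NaH (1.05 equiv), toluene, 0 °C to rt; then 2 (1.0 equiv), rt to 60 °C
Reagents that add atoms: prenyl bromide (2), CC(C)=CCBr
Why: Ortho C-prenylation of a sodium phenoxide that reacts as a tight ion pair in toluene; the two open ring carbons of 1 are equivalent, each ortho to one oxygen and para to the other, so mono-alkylation can give only 4, and limiting 2 holds back a second prenylation.

Step 2
Reactants: 4 methyl 2,6-dihydroxy-4-methyl-3-(3-methylbut-2-en-1-yl)benzoate; 5 2-bromo-N-methoxy-N-methylacetamide
Product: 6 methyl 2-hydroxy-6-{2-[methoxy(methyl)amino]-2-oxoethoxy}-4-methyl-3-(3-methylbut-2-en-1-yl)benzoate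
Conditions: K2CO3 (1.2 equiv), 5 (1.05 equiv), acetone, 50 °C
Reagents that add atoms: 2-bromo-N-methoxy-N-methylacetamide (5), CON(C)C(=O)CBr
Why: Williamson ether synthesis with an α-bromo amide; the hydroxyl next to the ring hydrogen (C2) is far less hindered than the one between the ester and the prenyl group (C6), and after the first alkylation the remaining phenol is locked in a hydrogen bond to the ester carbonyl and resists a second one.

Step 3
Reactants: 6 methyl 2-hydroxy-6-{2-[methoxy(methyl)amino]-2-oxoethoxy}-4-methyl-3-(3-methylbut-2-en-1-yl)benzoate; 7 methyl 2,4-dioxopentanoate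
Product: 11 methyl 7-[3-hydroxy-2-(methoxycarbonyl)-5-methyl-4-(3-methylbut-2-en-1-yl)phenoxy]-2,4,6-trioxoheptanoate, via lithium phenoxide 8 (not isolated), via dilithium dienediolate 9 (not isolated), via trilithium adduct 10 (not isolated)
Conditions: 7 (2 equiv), LiN(iPr)2 (commercial solution, 4.1 equiv), THF, −78 to −20 °C; add 8 [from 6, LiN(SiMe3)2 (1.05 equiv), THF, −78 °C]; −78 to −20 °C; AcOH, then pH 5 buffer; 11 taken on crude
Reagents that add atoms: methyl 2,4-dioxopentanoate (7), COC(=O)C(=O)CC(C)=O
Why: γ-Acylation of a 1,3-dicarbonyl dianion by a Weinreb amide; the terminal carbanion of 9 is its most nucleophilic site and the only CH2 terminus the chain has, the chelated adduct 10 persists until the acid quench so the acidic product cannot consume 9, and the phenol is masked as lithium salt 8, which also shields the ring A ester.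

Step 4
Reactants: 11 methyl 7-[3-hydroxy-2-(methoxycarbonyl)-5-methyl-4-(3-methylbut-2-en-1-yl)phenoxy]-2,4,6-trioxoheptanoate
Product: 13 methyl 6-[2,4-dihydroxy-6-(methoxycarbonyl)phenoxy]-2-hydroxy-4-methyl-3-(3-methylbut-2-en-1-yl)benzoate, via cyclic aldol 12 (not isolated)
Conditions: K2CO3 (3 equiv), MeOH, 0 °C to rt (40 °C if slow); then 1 M HCl to pH 4, 0 °C
Reagents that add atoms: none
Why: Carbonate converts 11 into its enolates; the minor form that is enolised from C6' towards the aryloxy-bearing carbon C1' while C2' remains a free ketone adds through C1' to C2', the carbonyl made most electrophilic by the adjacent ester, and gives aldol 12. This is a 6-(enolendo)-exo-trig closure, the ring being made of chain carbons C2 to C7. E1cB loss of the tertiary hydroxyl of 12 and enolisation of the two remaining ring ketones give the benzene ring of 13, which takes the sequence out of all equilibria. The closest known reaction type is the base-induced aldol cyclisation and aromatisation of 1,3,5-triketones and triketo esters to resorcinols. No stereocentre survives, since the two of 12 are erased on dehydration. The step needs C1' to choose C2' over the ring A ester (five-membered Dieckmann closure to a benzofuranone) and needs C-cyclisation to beat O-cyclisation to a 4-pyranone and attack of C5' on the chain ester; the first is secured by the two ortho substituents and the ortho phenoxide of the ring A ester, the second by the basic medium, in which enol oxygens add poorly to carbonyl carbon, and the third by the reversibility of that Claisen-type closure in methanol against the irreversible aromatisation.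

Step 5
Reactants: 13 methyl 6-[2,4-dihydroxy-6-(methoxycarbonyl)phenoxy]-2-hydroxy-4-methyl-3-(3-methylbut-2-en-1-yl)benzoate; 14 iodomethane
Product: 15 methyl 6-[2,4-dimethoxy-6-(methoxycarbonyl)phenoxy]-2-hydroxy-4-methyl-3-(3-methylbut-2-en-1-yl)benzoate
Conditions: MeI (2.2 equiv), K2CO3 (2.5 equiv), acetone, rt
Reagents that add atoms: iodomethane (14), CI
Why: Williamson O-methylation under weak base; the two ring B phenols are not ortho to any carbonyl and are more acidic and accessible than the C6 hydroxyl of ring A, which is chelated to its ester and flanked by the prenyl group, so two equivalents of 14 at room temperature should stop at 15.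

Step 6
Reactants: 15 methyl 6-[2,4-dimethoxy-6-(methoxycarbonyl)phenoxy]-2-hydroxy-4-methyl-3-(3-methylbut-2-en-1-yl)benzoate
Product: 17 methyl 2-hydroxy-6-[2-(hydroxymethyl)-4,6-dimethoxyphenoxy]-4-methyl-3-(3-methylbut-2-en-1-yl)benzoate, via sodium phenoxide 16 (not isolated)
Conditions: NaH (1.05 equiv), THF, 0 °C; then LiBH4 (2 equiv), 0 to 40 °C; dilute aq. HCl to pH 6, 0 °C
Reagents that add atoms: none
Why: Chemoselective ester reduction with LiBH4; the ring B ester has one ortho substituent and behaves as a normal aryl ester, whereas the ring A ester lies between the aryloxy group and the phenoxide of 16, a vinylogous carboxylate that is sterically screened and electronically deactivated, and forming the phenoxide with NaH first keeps the acidic proton from liberating borane next to the prenyl alkene.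

## Compound list

1 | methyl 2,6-dihydroxy-4-methylbenzoate | COC(=O)c1c(O)cc(C)cc1O | starting material
2 | prenyl bromide (1-bromo-3-methylbut-2-ene) | CC(C)=CCBr | starting material
3 | sodium 3-hydroxy-2-(methoxycarbonyl)-5-methylphenolate (monosodium salt of 1) | [Na+].COC(=O)c1c(O)cc(C)cc1[O-] | intermediate
4 | methyl 2,6-dihydroxy-4-methyl-3-(3-methylbut-2-en-1-yl)benzoate | COC(=O)c1c(O)cc(C)c(CC=C(C)C)c1O | intermediate
5 | 2-bromo-N-methoxy-N-methylacetamide | CON(C)C(=O)CBr | starting material
6 | methyl 2-hydroxy-6-{2-[methoxy(methyl)amino]-2-oxoethoxy}-4-methyl-3-(3-methylbut-2-en-1-yl)benzoate | COC(=O)c1c(OCC(=O)N(C)OC)cc(C)c(CC=C(C)C)c1O | intermediate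
7 | methyl 2,4-dioxopentanoate | COC(=O)C(=O)CC(C)=O | starting material
8 | lithium phenoxide of 6 | [Li+].COC(=O)c1c(OCC(=O)N(C)OC)cc(C)c(CC=C(C)C)c1[O-] | intermediate
9 | dilithium 1-methoxy-1-oxopenta-2,4-diene-2,4-diolate (dianion of 7) | [Li+].[Li+].COC(=O)C([O-])=CC([O-])=C | intermediate
10 | trilithium salt of the tetrahedral N-methoxy-N-methyl adduct of 8 and 9 (racemic at the tetrahedral carbon) | [Li+].[Li+].[Li+].COC(=O)C([O-])=CC(=O)CC([O-])(COc1cc(C)c(CC=C(C)C)c([O-])c1C(=O)OC)N(C)OC | intermediate
11 | methyl 7-[3-hydroxy-2-(methoxycarbonyl)-5-methyl-4-(3-methylbut-2-en-1-yl)phenoxy]-2,4,6-trioxoheptanoate | COC(=O)c1c(OCC(=O)CC(=O)CC(=O)C(=O)OC)cc(C)c(CC=C(C)C)c1O | intermediate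
12 | methyl 2-hydroxy-6-{[2-hydroxy-2-(methoxycarbonyl)-4,6-dioxocyclohexyl]oxy}-4-methyl-3-(3-methylbut-2-en-1-yl)benzoate (racemic mixture of diastereomers) | COC(=O)c1c(OC2C(=O)CC(=O)CC2(O)C(=O)OC)cc(C)c(CC=C(C)C)c1O | intermediate
13 | methyl 6-[2,4-dihydroxy-6-(methoxycarbonyl)phenoxy]-2-hydroxy-4-methyl-3-(3-methylbut-2-en-1-yl)benzoate | COC(=O)c1c(Oc2c(C(=O)OC)cc(O)cc2O)cc(C)c(CC=C(C)C)c1O | intermediate
14 | iodomethane | CI | starting material
15 | methyl 6-[2,4-dimethoxy-6-(methoxycarbonyl)phenoxy]-2-hydroxy-4-methyl-3-(3-methylbut-2-en-1-yl)benzoate | COC(=O)c1c(Oc2c(C(=O)OC)cc(OC)cc2OC)cc(C)c(CC=C(C)C)c1O | intermediate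
16 | sodium phenoxide of 15 | [Na+].COC(=O)c1c(Oc2c(C(=O)OC)cc(OC)cc2OC)cc(C)c(CC=C(C)C)c1[O-] | intermediate
17 | methyl 2-hydroxy-6-[2-(hydroxymethyl)-4,6-dimethoxyphenoxy]-4-methyl-3-(3-methylbut-2-en-1-yl)benzoate (CNP0583011.0) | COC(=O)c1c(Oc2c(CO)cc(OC)cc2OC)cc(C)c(CC=C(C)C)c1O | target

## Step count and least certain steps

Total step count: 6. Longest linear sequence: 6 steps (1 to 17); the other components (2, 5, 7, 14) are bought.

**Step 4 (key step).** The chain is expected to rest as its most stable enolate, spread over C2' to C4', which switches off the acceptor carbonyl. Ring closure may therefore be slow, and O-cyclisation to a pyranone during acidification, base-induced chain cleavage or Dieckmann closure onto the ring A ester could take over. Fallback: set out from 4 and make the diaryl ether directly by a copper-catalysed Ullmann etherification with methyl 2-bromo-3,5-dimethoxybenzoate F1 (CuI, N,N-dimethylglycine, Cs2CO3, dioxane, 100 °C), which should couple at the less hindered C2 hydroxyl and whose ortho ester activates the bromide. This gives 15 and rejoins the route there, ahead of step 6.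

**Step 3.** Proton transfer from the OCH2 group of 8 to the strongly basic 9 may outrun addition, or 9 may condense with itself through its ester, so that 6 is recovered. Fallback: set out from 4 and bring in the whole chain in masked form. Methyl 6-methyl-4-oxo-4H-pyran-2-carboxylate F2, the cyclodehydrated form of a trioxoheptanoate, is brominated at its methyl group (N-bromosuccinimide, radical initiator, PhCF3, reflux) to methyl 6-(bromomethyl)-4-oxo-4H-pyran-2-carboxylate F3. K2CO3 in acetone alkylates the C2 hydroxyl of 4 with F3 to give methyl 6-{[3-hydroxy-2-(methoxycarbonyl)-5-methyl-4-(3-methylbut-2-en-1-yl)phenoxy]methyl}-4-oxo-4H-pyran-2-carboxylate F4. Aqueous K2CO3 in MeOH then opens the pyranone by conjugate addition of hydroxide and ring fission, the classical unmasking of a 4-pyranone to a triketone. This comes back to the route at 11, which is formed in the flask and cyclised as in step 4.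

**Step 1.** O-alkylation and a second C-alkylation may compete with the single C-prenylation. Fallback: set out from 1 and 2 under O-alkylating conditions (K2CO3, acetone) to give methyl 2-hydroxy-4-methyl-6-[(3-methylbut-2-en-1-yl)oxy]benzoate F5, then move the prenyl group from oxygen to carbon on montmorillonite K10 in CH2Cl2 (0 °C to rt). Migration to the carbon ortho or para to the ether oxygen gives the same compound, because these two positions become equivalent once that oxygen is a phenol again. This rejoins the route at 4.

**Step 2.** The wrong phenol, or both phenols, may be alkylated. Fallback: change the order. Alkylate symmetric 1 with 5 (K2CO3, acetone), where no regiochemical question arises, to give methyl 2-hydroxy-6-{2-[methoxy(methyl)amino]-2-oxoethoxy}-4-methylbenzoate F6. Then prenylate the sodium phenoxide of F6 with 2 in toluene (NaH, 0 °C to rt), where the metal-bound oxygen directs the electrophile to its one free ortho carbon. This rejoins the route at 6.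

**Step 6.** Hydride may be delivered to the ring A ester from boron bound to the neighbouring oxygen, or borane released by incomplete metalation may hydroborate the prenyl alkene. Fallback: set out from 15 and differentiate the esters by hydrolysis instead of reduction. LiOH in THF/water at rt should saponify only the ring B ester, since the ring A ester has two ortho substituents and sits next to a phenoxide. This gives 2-[3-hydroxy-2-(methoxycarbonyl)-5-methyl-4-(3-methylbut-2-en-1-yl)phenoxy]-3,5-dimethoxybenzoic acid F7. Ethyl chloroformate and N-methylmorpholine in THF at −15 °C convert F7 into the mixed carbonic anhydride, ethoxycarbonyl 2-[3-hydroxy-2-(methoxycarbonyl)-5-methyl-4-(3-methylbut-2-en-1-yl)phenoxy]-3,5-dimethoxybenzoate F8. NaBH4 in THF/water at 0 °C reduces F8 to the benzylic alcohol without touching the methyl ester or the alkene. This rejoins the route at 17.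

## Further compounds

F1 | step 4 | methyl 2-bromo-3,5-dimethoxybenzoate | COC(=O)c1cc(OC)cc(OC)c1Br
F2 | step 3 | methyl 6-methyl-4-oxo-4H-pyran-2-carboxylate | COC(=O)C1=CC(=O)C=C(C)O1
F3 | step 3 | methyl 6-(bromomethyl)-4-oxo-4H-pyran-2-carboxylate | COC(=O)C1=CC(=O)C=C(CBr)O1
F4 | step 3 | methyl 6-{[3-hydroxy-2-(methoxycarbonyl)-5-methyl-4-(3-methylbut-2-en-1-yl)phenoxy]methyl}-4-oxo-4H-pyran-2-carboxylate | COC(=O)C1=CC(=O)C=C(COc2cc(C)c(CC=C(C)C)c(O)c2C(=O)OC)O1
F5 | step 1 | methyl 2-hydroxy-4-methyl-6-[(3-methylbut-2-en-1-yl)oxy]benzoate | COC(=O)c1c(O)cc(C)cc1OCC=C(C)C
F6 | step 2 | methyl 2-hydroxy-6-{2-[methoxy(methyl)amino]-2-oxoethoxy}-4-methylbenzoate | COC(=O)c1c(OCC(=O)N(C)OC)cc(C)cc1O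
F7 | step 6 | 2-[3-hydroxy-2-(methoxycarbonyl)-5-methyl-4-(3-methylbut-2-en-1-yl)phenoxy]-3,5-dimethoxybenzoic acid | COC(=O)c1c(Oc2c(C(=O)O)cc(OC)cc2OC)cc(C)c(CC=C(C)C)c1O
F8 | step 6 | ethoxycarbonyl 2-[3-hydroxy-2-(methoxycarbonyl)-5-methyl-4-(3-methylbut-2-en-1-yl)phenoxy]-3,5-dimethoxybenzoate (mixed carbonic anhydride) | COC(=O)c1c(Oc2c(C(=O)OC(=O)OCC)cc(OC)cc2OC)cc(C)c(CC=C(C)C)c1O
A1 | alternative 1 | methyl 4-(methoxymethoxy)-6-methyl-5-(3-methylbut-2-en-1-yl)-2-oxo-2H-pyran-3-carboxylate | COC(=O)C1=C(OCOC)C(CC=C(C)C)=C(C)OC1=O
A2 | alternative 1 | tert-butyl{[2-(ethynyloxy)-3,5-dimethoxyphenyl]methoxy}dimethylsilane | C#COc1c(CO[Si](C)(C)C(C)(C)C)cc(OC)cc1OC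
A3 | alternative 1 | methyl 6-[2-({[tert-butyl(dimethyl)silyl]oxy}methyl)-4,6-dimethoxyphenoxy]-2-(methoxymethoxy)-4-methyl-3-(3-methylbut-2-en-1-yl)benzoate | COC(=O)c1c(Oc2c(CO[Si](C)(C)C(C)(C)C)cc(OC)cc2OC)cc(C)c(CC=C(C)C)c1OCOC
A4 | alternative 2 | 3-(methoxymethoxy)-5-methyl-4-(3-methylbut-2-en-1-yl)-2-(trimethylsilyl)phenyl trifluoromethanesulfonate | COCOc1c([Si](C)(C)C)c(OS(=O)(=O)C(F)(F)F)cc(C)c1CC=C(C)C
A5 | alternative 2 | 2-(dimethoxymethyl)-4,6-dimethoxyphenyl methyl carbonate | COC(=O)Oc1c(C(OC)OC)cc(OC)cc1OC
A6 | alternative 2 | methyl 6-[2-(dimethoxymethyl)-4,6-dimethoxyphenoxy]-2-(methoxymethoxy)-4-methyl-3-(3-methylbut-2-en-1-yl)benzoate | COC(=O)c1c(Oc2c(C(OC)OC)cc(OC)cc2OC)cc(C)c(CC=C(C)C)c1OCOC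
A7 | alternative 3 | lavandulic acid, 5-methyl-2-(prop-1-en-2-yl)hex-4-enoic acid (racemic) | CC(C)=CCC(C(C)=C)C(=O)O
A8 | alternative 3 | 1,1-bis(trimethylsilyloxy)-5-methyl-2-(prop-1-en-2-yl)hexa-1,4-diene | CC(C)=CCC(C(C)=C)=C(O[Si](C)(C)C)O[Si](C)(C)C
A9 | alternative 3 | methyl 3-[2-({[tert-butyl(dimethyl)silyl]oxy}methyl)-4,6-dimethoxyphenoxy]prop-2-ynoate | COC(=O)C#COc1c(CO[Si](C)(C)C(C)(C)C)cc(OC)cc1OC
A10 | alternative 3 | methyl 6-[2-({[tert-butyl(dimethyl)silyl]oxy}methyl)-4,6-dimethoxyphenoxy]-2-hydroxy-4-methyl-3-(3-methylbut-2-en-1-yl)benzoate | COC(=O)c1c(Oc2c(CO[Si](C)(C)C(C)(C)C)cc(OC)cc2OC)cc(C)c(CC=C(C)C)c1O
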